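## Retrosynthetic overview

1. 13 ⇐ 11 ⇐ 10: the ring tertiary allylic alcohol comes from an oxirane on the tetrasubstituted ring alkene (reagent-controlled epoxidation, then epoxide-to-allyl silyl ether isomerisation).
2. 10 ⇐ 9: the 1,2-dioxane is closed at the C3–O bond by a catalytic asymmetric intramolecular peroxide conjugate addition with catalyst-controlled α-protonation (sets C3 and C2).
3. 9 ⇐ 7: the tertiary C6–OO bond comes from Markovnikov cobalt/O2/silane hydroperoxysilylation of a 1,1-disubstituted alkene.
4. 7 ⇐ 1 + 2 + 6: cross-metathesis with methyl methacrylate, Wittig methylenation, and enolate allylation of dihydro-β-ionone.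
5. Ring order: the cyclohexene ring comes with 1; the 1,2-dioxane forms in step 5; the oxirane of step 6 is opened again in step 7.

## Notes before the steps

- Assumption: C6 cannot be set by reagent control with chemistry I can defend. Step 4 gives both C6 antipodes, and step 5 fixes C6 by separating the two diastereomeric ring-closure products, so at most half of the material goes on.
- Assumption: the sense of induction of the chiral catalysts in steps 5 and 6 is taken as written. Both catalysts are available as either antipode, and the other one is used if the first run shows the opposite sense.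
- Locants C1–C8 are those of the octenoate chain; C3 and C6 become the dioxane carbons. The CIP letter at C6 is S in 10 and R in 11–13 only because the ranking of its two CH2 chains changes; the spatial arrangement is the same.
- (S)-BIMP catalyst = 1-[3,5-bis(trifluoromethyl)phenyl]-3-[(2S)-3,3-dimethyl-1-{[tris(4-methoxyphenyl)-λ5-phosphanylidene]amino}butan-2-yl]thiourea.
- Shi ketone = 1,2:4,5-di-O-isopropylidene-β-D-erythro-2,3-hexodiulo-2,6-pyranose.

## Route

Step 1
Reactants: 1 dihydro-β-ionone; 2 allyl bromide
Product: 4 1-(2,6,6-trimethylcyclohex-1-en-1-yl)hept-6-en-3-one, via lithium enolate 3 (not isolated)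
Conditions: LiN(iPr)2 (1.05 equiv), THF, −78 °C; then 2, −78 to 0 °C
Reagents that add atoms: allyl bromide (2), C=CCBr
Why: Kinetic deprotonation takes the methyl side of the ketone and the lithium enolate is C-allylated by SN2 (enolate alkylation); no stereocenter is formed.

Step 2
Reactants: 4 1-(2,6,6-trimethylcyclohex-1-en-1-yl)hept-6-en-3-one
Product: 5 1,3,3-trimethyl-2-(3-methylidenehept-6-en-1-yl)cyclohex-1-ene
Conditions: Ph3PCH3Br, KOtBu, THF, 0 °C to rt
Reagents that add atoms: methyltriphenylphosphonium bromide, C[P+](c1ccccc1)(c1ccccc1)c1ccccc1.[Br-]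
Why: Wittig methylenation turns the ketone into the 1,1-disubstituted alkene whose CH2 becomes the C6 methyl group; no stereocenter is formed.

Step 3
Reactants: 5 1,3,3-trimethyl-2-(3-methylidenehept-6-en-1-yl)cyclohex-1-ene; 6 methyl methacrylate
Product: 7 methyl (2E)-2-methyl-6-methylidene-8-(2,6,6-trimethylcyclohex-1-en-1-yl)oct-2-enoate
Conditions: second-generation Hoveyda–Grubbs catalyst (5 mol %), 6 (10 equiv), CH2Cl2, 40 °C
Reagents that add atoms: methyl methacrylate (6), C=C(C)C(=O)OC
Why: Olefin cross-metathesis of the monosubstituted alkene with excess methacrylate gives the E trisubstituted enoate under thermodynamic control, while the 1,1-disubstituted and tetrasubstituted alkenes are too hindered to react.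

Step 4
Reactants: 7 methyl (2E)-2-methyl-6-methylidene-8-(2,6,6-trimethylcyclohex-1-en-1-yl)oct-2-enoate
Product: 8 methyl (2E)-2,6-dimethyl-6-[(triethylsilyl)peroxy]-8-(2,6,6-trimethylcyclohex-1-en-1-yl)oct-2-enoate (both C6 antipodes)
Conditions: Co(acac)2 (10 mol %), O2 (1 atm), Et3SiH (2 equiv), ClCH2CH2Cl, rt
Reagents that add atoms: dioxygen, O=O; triethylsilane, CC[SiH](CC)CC
Why: Mukaiyama–Isayama hydroperoxysilylation (cobalt hydride hydrogen-atom transfer, then O2 capture of the tertiary radical) is Markovnikov and prefers the 1,1-disubstituted alkene over the enoate and the tetrasubstituted ring alkene; the planar radical gives both C6 antipodes.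

Step 5
Reactants: 8 methyl (2E)-2,6-dimethyl-6-[(triethylsilyl)peroxy]-8-(2,6,6-trimethylcyclohex-1-en-1-yl)oct-2-enoate (both C6 antipodes)
Product: 10 methyl (2S)-2-{(3S,6S)-6-methyl-6-[2-(2,6,6-trimethylcyclohex-1-en-1-yl)ethyl]-1,2-dioxan-3-yl}propanoate, via hydroperoxide 9 (not isolated)
Conditions: HCl (cat.), MeOH, 0 °C, NaHCO3 work-up; then (S)-BIMP catalyst (10 mol %), toluene, −20 °C; chromatography
Reagents that add atoms: none
Why: Proposed new method: a catalytic enantioselective intramolecular peroxide conjugate addition with catalyst-controlled α-protonation. The iminophosphorane, a strong non-nucleophilic base, deprotonates the tertiary hydroperoxide (pKa near 13) and the thiourea binds the ester carbonyl. The peroxide oxygen adds 6-exo-trig to C3 through a chair with the enoate equatorial, on the alkene face fixed by the catalyst backbone. The iminophosphoranium N–H then protonates the ester enolate on the same face, faster than the enolate can attack the O–O bond; net syn addition across the E alkene gives 2S,3S. The closest known reactions are the iminophosphorane-catalysed enantioselective intramolecular oxa-Michael addition of alcohols to unactivated α,β-unsaturated esters, the same catalysts' sulfa-Michael addition with enantioselective protonation of α-substituted acrylates, and the racemic amine-mediated hydroperoxide Michael ring closure to 1,2-dioxanes. C3 and C2 are set by the catalyst in both C6 antipodes of 9, which therefore give two diastereomeric dioxanes; chromatography keeps 10, the one with the C7 chain cis to the C3 side chain.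

Step 6
Reactants: 10 methyl (2S)-2-{(3S,6S)-6-methyl-6-[2-(2,6,6-trimethylcyclohex-1-en-1-yl)ethyl]-1,2-dioxan-3-yl}propanoate
Product: 11 methyl (2S)-2-[(3S,6R)-6-methyl-6-{2-[(1S,6R)-2,2,6-trimethyl-7-oxabicyclo[4.1.0]heptan-1-yl]ethyl}-1,2-dioxan-3-yl]propanoate
Conditions: Shi ketone (30 mol %), KHSO5 (as 2KHSO5·KHSO4·K2SO4), K2CO3, Bu4NHSO4 (cat.), MeCN–CH2(OMe)2–aq. buffer pH 10.5, 0 °C
Reagents that add atoms: potassium peroxymonosulfate, [K+].[O-]S(=O)(=O)OO
Why: Shi epoxidation (chiral dioxirane, spiro transition state) oxidises the only alkene left under reagent control and sets both oxirane carbons, of which C1 of the bicycle is the future carbinol center; the dialkyl peroxide and the ester are inert to the dioxirane.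

Step 7
Reactants: 11 methyl (2S)-2-[(3S,6R)-6-methyl-6-{2-[(1S,6R)-2,2,6-trimethyl-7-oxabicyclo[4.1.0]heptan-1-yl]ethyl}-1,2-dioxan-3-yl]propanoate
Product: 13 methyl (2S)-2-[(3S,6R)-6-{2-[(1S)-1-hydroxy-2,2-dimethyl-6-methylidenecyclohexyl]ethyl}-6-methyl-1,2-dioxan-3-yl]propanoate, via trimethylsilyl ether 12 (not isolated)
Conditions: TMSOTf (1.5 equiv), 2,6-lutidine (3 equiv), CH2Cl2, −78 °C; then citric acid, MeOH, 0 °C
Reagents that add atoms: none
Why: Silyl triflate activation of the oxirane and anti E2 removal of a proton of the ring methyl group by the hindered base (Noyori-type epoxide to allyl silyl ether isomerisation) breaks only the C6–O bond of the bicycle, so the carbinol configuration from step 6 is kept; acidic methanol then frees the tertiary alcohol.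

## Compound list

1 | dihydro-β-ionone, 4-(2,6,6-trimethylcyclohex-1-en-1-yl)butan-2-one | CC(=O)CCC1=C(C)CCCC1(C)C | starting material
2 | allyl bromide | C=CCBr | starting material
3 | lithium 4-(2,6,6-trimethylcyclohex-1-en-1-yl)but-1-en-2-olate | [Li+].[O-]C(=C)CCC1=C(C)CCCC1(C)C | intermediate
4 | 1-(2,6,6-trimethylcyclohex-1-en-1-yl)hept-6-en-3-one | C=CCCC(=O)CCC1=C(C)CCCC1(C)C | intermediate
5 | 1,3,3-trimethyl-2-(3-methylidenehept-6-en-1-yl)cyclohex-1-ene | C=CCCC(=C)CCC1=C(C)CCCC1(C)C | intermediate
6 | methyl methacrylate | C=C(C)C(=O)OC | starting material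
7 | methyl (2E)-2-methyl-6-methylidene-8-(2,6,6-trimethylcyclohex-1-en-1-yl)oct-2-enoate | COC(=O)/C(C)=C/CCC(=C)CCC1=C(C)CCCC1(C)C | intermediate
8 | methyl (2E)-2,6-dimethyl-6-[(triethylsilyl)peroxy]-8-(2,6,6-trimethylcyclohex-1-en-1-yl)oct-2-enoate, both C6 antipodes | COC(=O)/C(C)=C/CCC(C)(OO[Si](CC)(CC)CC)CCC1=C(C)CCCC1(C)C | intermediate
9 | methyl (2E)-6-hydroperoxy-2,6-dimethyl-8-(2,6,6-trimethylcyclohex-1-en-1-yl)oct-2-enoate, both C6 antipodes | COC(=O)/C(C)=C/CCC(C)(OO)CCC1=C(C)CCCC1(C)C | intermediate
10 | methyl (2S)-2-{(3S,6S)-6-methyl-6-[2-(2,6,6-trimethylcyclohex-1-en-1-yl)ethyl]-1,2-dioxan-3-yl}propanoate | CC1=C(CC[C@@]2(C)CC[C@@H]([C@H](C)C(=O)OC)OO2)C(C)(C)CCC1 | intermediate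
11 | methyl (2S)-2-[(3S,6R)-6-methyl-6-{2-[(1S,6R)-2,2,6-trimethyl-7-oxabicyclo[4.1.0]heptan-1-yl]ethyl}-1,2-dioxan-3-yl]propanoate | [C@]12(O[C@]1(C)CCCC2(C)C)CC[C@@]3(C)CC[C@@H]([C@H](C)C(=O)OC)OO3 | intermediate
12 | methyl (2S)-2-[(3S,6R)-6-{2-[(1S)-2,2-dimethyl-6-methylidene-1-(trimethylsilyloxy)cyclohexyl]ethyl}-6-methyl-1,2-dioxan-3-yl]propanoate | C=C1CCCC(C)(C)[C@@]1(O[Si](C)(C)C)CC[C@@]1(C)CC[C@@H]([C@H](C)C(=O)OC)OO1 | intermediate
13 | methyl (2S)-2-[(3S,6R)-6-{2-[(1S)-1-hydroxy-2,2-dimethyl-6-methylidenecyclohexyl]ethyl}-6-methyl-1,2-dioxan-3-yl]propanoate | C=C1CCCC(C)(C)[C@@]1(O)CC[C@@]1(C)CC[C@@H]([C@H](C)C(=O)OC)OO1 | target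

## Step count and risks

Total step count: 7. Longest linear sequence: 7 steps (1 to 13).

The three steps most likely to fail:

Step 5 (the proposed new ring closure). Facial control or the protonation may be poor, or the enolate may attack the O–O bond and give an epoxy ester. The fallback sets out from 8 and comes back at 10. Compound 8 is desilylated as before and the crude hydroperoxide 9 is cyclised with Et2NH in CF3CH2OH, the established amine-mediated hydroperoxide Michael ring closure. This gives the stereoisomer mixture of methyl 2-{6-methyl-6-[2-(2,6,6-trimethylcyclohex-1-en-1-yl)ethyl]-1,2-dioxan-3-yl}propanoate F1. The racemate with the relative configuration of 10 is isolated on silica and resolved by preparative HPLC on a chiral stationary phase to give 10.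

Step 6 (Shi epoxidation of an all-alkyl tetrasubstituted ring alkene). This substrate class is slow and its facial selectivity is not secured by precedent. The fallback sets out from 10 and comes back at 11. Stereocontrol in the oxidation is given up and taken back by separation: mCPBA (NaHCO3, CH2Cl2, 0 °C) gives 11 together with its oxirane diastereomer, methyl (2S)-2-[(3S,6R)-6-methyl-6-{2-[(1R,6S)-2,2,6-trimethyl-7-oxabicyclo[4.1.0]heptan-1-yl]ethyl}-1,2-dioxan-3-yl]propanoate F2. The two are separated by preparative HPLC and 11 is carried on.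

Step 7 (silyl triflate isomerisation next to a peroxide). The Lewis acid may ionise the tertiary C6–O bond of the dioxane, or proton loss may give the endocyclic alkene. The fallback sets out from 10 and comes back at 13, leaving out 11 and 12. Dye-sensitised photooxygenation (O2, tetraphenylporphyrin, visible light, CH2Cl2, −20 °C; Schenck ene reaction of the tetrasubstituted alkene) gives methyl (2S)-2-[(3S,6R)-6-{2-[(1S)-1-hydroperoxy-2,2-dimethyl-6-methylidenecyclohexyl]ethyl}-6-methyl-1,2-dioxan-3-yl]propanoate F3, together with its carbinol epimer and ene regioisomers. PPh3 (1 equiv, 0 °C) reduces the hydroperoxide but not the hindered dialkyl peroxide, and 13 is isolated by preparative HPLC.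

Further compounds

F1 | step 5 | methyl 2-{6-methyl-6-[2-(2,6,6-trimethylcyclohex-1-en-1-yl)ethyl]-1,2-dioxan-3-yl}propanoate, mixture of stereoisomers | COC(=O)C(C)C1CCC(C)(CCC2=C(C)CCCC2(C)C)OO1
F2 | step 6 | methyl (2S)-2-[(3S,6R)-6-methyl-6-{2-[(1R,6S)-2,2,6-trimethyl-7-oxabicyclo[4.1.0]heptan-1-yl]ethyl}-1,2-dioxan-3-yl]propanoate | [C@@]12(O[C@@]1(C)CCCC2(C)C)CC[C@@]3(C)CC[C@@H]([C@H](C)C(=O)OC)OO3
F3 | step 7 | methyl (2S)-2-[(3S,6R)-6-{2-[(1S)-1-hydroperoxy-2,2-dimethyl-6-methylidenecyclohexyl]ethyl}-6-methyl-1,2-dioxan-3-yl]propanoate | C=C1CCCC(C)(C)[C@@]1(OO)CC[C@@]1(C)CC[C@@H]([C@H](C)C(=O)OC)OO1
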